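## The problem

The target is a (3R)-isoflavan. Ring A (C4a–C8a) is fused to the dihydropyran ring C (O1, C2, C3, C4); ring B (C1'–C6') sits on C3 and carries an angularly fused 2,2-dimethyl-2H-pyran, ring D (O1'', C2'', C3''=C4''), closed from O2' onto C3'.

- **Stereocentre.** C3 is the only one. It is a methine flanked by two methylene groups (C2 on O1, C4 on C4a) and has no neighbouring stereocentre or heteroatom that could direct its formation, so it must be set by a catalyst.
- **Ring A regiochemistry.** Ring A is a phloroglucinol with three different oxygens (O1, 5-OMe, 7-OH), and C4 must sit between O1 and the methoxy group.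
- **Ring B regiochemistry.** Ring B is a resorcinol whose C3' lies between O2' and O4'. Ring D must close onto O2' and not onto O4'.
- **Sensitive groups.** The C3''=C4'' bond of ring D is a cis-styrene. It rules out hydrogenolysis or hydrogenation over Pd, peracids and strong acid. Both arenes are electron-rich enough to be alkylated by formaldehyde equivalents or oxidised.
- **Enabling feature.** C3 is benzylic to ring B and adjacent to C2, and C2 is bound to O1, the phenolic oxygen of ring A. If C2 is raised to a lactone carbonyl (3-aryl-dihydrocoumarin 10), C3–H becomes α to an aryl ester as well as benzylic. It then epimerises under alkoxide, and C2 is the only ring atom that still needs reduction. A dynamic kinetic hydrogenation can therefore funnel racemic 10 into one enantiomer of diol 12, after which nothing acidifies C3–H.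

## Retrosynthesis

**14 ⇒ 13 ⇒ 12 (O1–C2).** The two methoxymethyl ethers of 13 mask 7-OH and 4'-OH. Ring C is cut at O1–C2, giving phenol-alcohol 12. The neighbouring cuts are worse: C4–C4a would need a Friedel–Crafts closure with open regiochemistry on ring A and a cation next to C3, and C3–C1' would need a stereospecific sp3–sp2 coupling to a doubly ortho-substituted arene. The O1–C2 cut leaves C3 untouched. The forward reaction is a 6-exo-tet Mitsunobu etherification on the only free phenol of 12.

**12 ⇒ rac-10 (key).** C2 is taken back to the lactone carbonyl and O1–C2 is reconnected as the aryl ester of racemic 10. The isolated stereocentre of 12 thereby becomes a base-labile α-aryl ester centre that needs no control when it is made. The forward reaction must reduce one enantiomer of 10 (and of aldehyde 11) faster than the other, more slowly than they interconvert, and without touching C3''=C4''.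

**10 ⇒ 9 (C3–H, C4–H).** Removing the two hydrogens gives coumarin 9, which is flat and achiral. The forward reaction is a 1,4-hydride addition that must spare the styrene of ring D.

**9 ⇒ 7 ⇒ 6 (ring D: C3'–C4'' and O1''–C2'').** Ring D is removed by the propargyl ether Claisen retron. The O2'/O4' question reduces to which phenol is free in 6. The regiochemistry at carbon is fixed because C1' is blocked and only C3' is open.

**6 ⇒ 2 + 4 (C3=C4 and the lactone O1–C2).** Coumarin 6 is cut into salicylaldehyde 2 and benzofuranone 4. Compound 4 is a C–H acidic, self-protected form of a (2-hydroxyaryl)acetic acid. Knoevenagel condensation followed by transfer of the acyl group from O2' to O1 builds the coumarin and releases O2' as the only free phenol, which is the one ring D needs. A ring B arylacetic acid with ring D already in place would need a longer preparation.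

**2 ⇒ 1 and 4 ⇒ 3.** Each is a single protection. In 1 the chelated 2-OH leaves only 4-OH reactive, and 3 has one hydroxyl. The oxygen pattern of ring A is bought with 1.

## Roads not taken

**Alternative 1:** the most obvious route keeps C4 as a ketone.
- Cut: acylation of ring A at C4a and insertion of C2 give racemic isoflavanone A1.
- Forward key step: transfer hydrogenation with dynamic kinetic resolution (RuCl(p-cymene)[(R,R)-TsDPEN], HCO2H/Et3N) gives cis-(3R,4R)-isoflavan-4-ol A2, whose C4 hydroxyl is then removed.
- Why the chosen plan is better: the C4 oxygen is the problem. Hydrogenolysis would saturate C3''=C4''. Ionic reduction passes through a C4 cation that 5-OMe and 7-OR stabilise strongly, and this cation can lose the C3 proton and flatten the stereocentre just made. A1 also needs a regiocontrolled C-acylation of an unsymmetrical phloroglucinol and a ring B arylacetic acid already carrying ring D. In the chosen plan C4 never carries a heteroatom.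

**Alternative 2:** cut C3–C4 as an auxiliary-controlled enolate alkylation.
- Cut: ring B arylacetic acid A3 is converted into the (R)-4-benzyloxazolidinone imide A4.
- Forward key step: the sodium enolate of A4 is alkylated with ring A benzyl bromide A5, and LiBH4 removes the auxiliary to give 12.
- Why the chosen plan is better: this costs a stoichiometric auxiliary and three steps to attach, use and remove it. A3 needs ring D built on an open-chain, separately protected arylacetate. A5 is a 2,4,6-trioxygenated benzyl bromide that ionises readily and is hard to store. The chosen plan reaches 12 with a catalyst and never needs A3 or A5.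

**Alternative 3:** cut C3–C4 and O1–C2 together.
- Cut: ring A o-quinone methide A6 and an activated ester of A3.
- Forward key step: a chiral isothiourea or N-heterocyclic carbene generates an enolate from A3 that adds to A6 in a formal [4+2] annulation, giving (R)-lactone A7 directly; LiBH4 would then give 12.
- Why the chosen plan is better: A7 has the same acidic C3–H that the chosen plan exploits, and here it must survive the amine or fluoride base that generates A6, so the enantiomeric purity is at risk in the step that creates it. A6 has no substituent on its methylene and an electron-rich ring, and tends to oligomerise. The chosen plan makes the same lactone as a racemate from two one-step building blocks and uses the lability of C3–H as the control element.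

Key step: step 7

Assumptions: 1 and 3 are treated as catalogue compounds; the (R)-ligand in step 7 is assigned by analogy with α-aryl lactone precedent, and its antipode would be used if the sense of induction proved opposite.

## Route

Step 1
Reactants: 1 2,4-dihydroxy-6-methoxybenzaldehyde
Product: 2 2-hydroxy-6-methoxy-4-(methoxymethoxy)benzaldehyde
Conditions: MOMCl (1.05 equiv), K2CO3, acetone, 0 °C to rt
Reagents that add atoms: chloromethyl methyl ether (MOMCl), COCCl
Why: Selective Williamson O-alkylation; the 2-OH is held in a hydrogen bond to the formyl group, so only the more acidic, unchelated 4-OH (para to CHO) reacts.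

Step 2
Reactants: 3 6-hydroxy-1-benzofuran-2(3H)-one
Product: 4 6-(methoxymethoxy)-1-benzofuran-2(3H)-one
Conditions: CH2(OMe)2 (excess), TsOH·H2O (cat.), CH2Cl2, reflux through 4 Å molecular sieves
Reagents that add atoms: dimethoxymethane, COCOC
Why: Acid-catalysed acetal exchange on the only hydroxyl; acid is chosen because base would enolise the acidic C3 methylene of the lactone, and the sieves remove methanol to drive the exchange.

Step 3
Reactants: 2 2-hydroxy-6-methoxy-4-(methoxymethoxy)benzaldehyde; 4 6-(methoxymethoxy)-1-benzofuran-2(3H)-one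
Product: 6 3-[2-hydroxy-4-(methoxymethoxy)phenyl]-5-methoxy-7-(methoxymethoxy)-2H-chromen-2-one, via Z-benzylidenebenzofuranone 5 (not isolated)
Conditions: Et3N (2 equiv), toluene, 110 °C, Dean–Stark
Reagents that add atoms: none
Why: Knoevenagel condensation of the C–H acidic lactone with the aldehyde, then intramolecular transesterification in which the ring A phenoxide attacks the five-membered lactone of the Z isomer and expels O2'; the conjugated six-membered α-pyrone is the thermodynamic sink and the E isomer equilibrates under the base. A non-nucleophilic amine is used so that the aryl lactone is not aminolysed.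

Step 4
Reactants: 6 3-[2-hydroxy-4-(methoxymethoxy)phenyl]-5-methoxy-7-(methoxymethoxy)-2H-chromen-2-one
Product: 7 5-methoxy-7-(methoxymethoxy)-3-[4-(methoxymethoxy)-2-(2-methylbut-3-yn-2-yloxy)phenyl]-2H-chromen-2-one
Conditions: 3-chloro-3-methylbut-1-yne (3 equiv), K2CO3, KI, CuI (5 mol%), acetone, 60 °C
Reagents that add atoms: 3-chloro-3-methylbut-1-yne, CC(C)(Cl)C#C
Why: Copper-assisted O-propargylation of a phenol with a tertiary propargylic chloride (standard preparation of 1,1-dimethylpropargyl aryl ethers); O2' is the only free hydroxyl, so the site of ring D is fixed here.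

Step 5
Reactants: 7 5-methoxy-7-(methoxymethoxy)-3-[4-(methoxymethoxy)-2-(2-methylbut-3-yn-2-yloxy)phenyl]-2H-chromen-2-one
Product: 9 5-methoxy-7-(methoxymethoxy)-3-[5-(methoxymethoxy)-2,2-dimethyl-2H-chromen-8-yl]-2H-chromen-2-one, via allenylphenol 8 (not isolated)
Conditions: o-xylene, 140 °C
Reagents that add atoms: none
Why: Aryl propargyl ether Claisen rearrangement to C3' (C1' is blocked), tautomerisation to the allenylphenol, 1,5-hydrogen shift and oxa-6π electrocyclisation give the 2,2-dimethyl-2H-chromene; the neutral thermal conditions leave the MOM ethers and the coumarin intact.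

Step 6
Reactants: 9 5-methoxy-7-(methoxymethoxy)-3-[5-(methoxymethoxy)-2,2-dimethyl-2H-chromen-8-yl]-2H-chromen-2-one
Product: 10 rac-5-methoxy-7-(methoxymethoxy)-3-[5-(methoxymethoxy)-2,2-dimethyl-2H-chromen-8-yl]-3,4-dihydro-2H-chromen-2-one
Conditions: Cu(OAc)2·H2O (5 mol%), 1,2-bis(diphenylphosphino)benzene (5 mol%), (EtO)2MeSiH (1.3 equiv), t-BuOH (1.3 equiv), toluene, 0 °C to rt
Reagents that add atoms: none
Why: Copper hydride conjugate reduction of a coumarin (Stryker-type 1,4-reduction): the hydride adds to C4 of the enoate and t-BuOH protonates the enolate at C3, while the unactivated styrene of ring D does not react under these conditions. C3 is formed as the racemate on purpose.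

Step 7
Reactants: 10 rac-5-methoxy-7-(methoxymethoxy)-3-[5-(methoxymethoxy)-2,2-dimethyl-2H-chromen-8-yl]-3,4-dihydro-2H-chromen-2-one
Product: 12 (2R)-3-[2-hydroxy-6-methoxy-4-(methoxymethoxy)phenyl]-2-[5-(methoxymethoxy)-2,2-dimethyl-2H-chromen-8-yl]propan-1-ol, via hydroxy aldehyde 11 (not isolated)
Conditions: H2 (10 atm), IrH2Cl[(R)-SpiroPAP] (0.5 mol%), KOtBu (2 equiv), n-PrOH, 25 °C; aq. NH4Cl
Reagents that add atoms: none
Why: Asymmetric hydrogenation of a racemic α-aryl lactone with dynamic kinetic resolution; the closest precedent is the iridium-catalysed hydrogenation of racemic α-aryl δ-valerolactones to chiral 1,5-diols, supported by the dynamic hydrogenation of racemic α-aryl aldehydes. The alkoxide interconverts the enantiomers of 10 through the lactone enolate, since C3–H is both benzylic to ring B and α to an aryl ester. The first outer-sphere hydride transfer from the Ir–H/N–H catalyst opens ring C to aldehyde 11, whose C3–H is more acidic still, so the two enantiomers stay in fast exchange. The chiral catalyst reduces the carbonyl of one enantiomer faster (Curtin–Hammett), so the whole racemate should drain into (R)-12. No ring is closed; ring C is opened here and closed again in step 8. The configuration at C3 is set only by the catalyst, and once C2 is an alcohol C3–H is no longer acidic and the centre is fixed. The step needs C=O over C=C chemoselectivity, which bifunctional iridium hydride catalysts of this type show, and enolisation faster than reduction, which the double activation of C3–H and two equivalents of base should secure. The MOM ethers are inert to base and hydride.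

Step 8
Reactants: 12 (2R)-3-[2-hydroxy-6-methoxy-4-(methoxymethoxy)phenyl]-2-[5-(methoxymethoxy)-2,2-dimethyl-2H-chromen-8-yl]propan-1-ol
Product: 13 (3R)-5-methoxy-7-(methoxymethoxy)-3-[5-(methoxymethoxy)-2,2-dimethyl-2H-chromen-8-yl]-3,4-dihydro-2H-chromene
Conditions: PPh3, DIAD, THF, 0 °C to rt
Reagents that add atoms: none
Why: Intramolecular Mitsunobu etherification (6-exo-tet) of the only free phenol onto the activated primary alcohol; displacement occurs at C2, so the C3 stereocentre is not involved and stays R.

Step 9
Reactants: 13 (3R)-5-methoxy-7-(methoxymethoxy)-3-[5-(methoxymethoxy)-2,2-dimethyl-2H-chromen-8-yl]-3,4-dihydro-2H-chromene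
Product: 14 (3R)-3-(5-hydroxy-2,2-dimethyl-2H-chromen-8-yl)-5-methoxy-3,4-dihydro-2H-chromen-7-ol (CNP0320659.1)
Conditions: HCl (3 M aq.), MeOH, 40 °C
Reagents that add atoms: none
Why: Acid-catalysed acetal cleavage of both MOM ethers; methanol traps the methoxymethyl cation as dimethoxymethane so it cannot alkylate ring A, and C3 has no ionisable or acidic neighbour under these conditions.

## Compound list

1 | 2,4-dihydroxy-6-methoxybenzaldehyde | COc1cc(O)cc(O)c1C=O | starting material
2 | 2-hydroxy-6-methoxy-4-(methoxymethoxy)benzaldehyde | COCOc1cc(O)c(C=O)c(OC)c1 | intermediate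
3 | 6-hydroxy-1-benzofuran-2(3H)-one | O=C1Cc2ccc(O)cc2O1 | starting material
4 | 6-(methoxymethoxy)-1-benzofuran-2(3H)-one | O=C1Cc2ccc(OCOC)cc2O1 | intermediate
5 | (Z)-3-[2-hydroxy-6-methoxy-4-(methoxymethoxy)benzylidene]-6-(methoxymethoxy)-1-benzofuran-2(3H)-one | O=C1Oc2cc(OCOC)ccc2/C1=C/c1c(O)cc(OCOC)cc1OC | intermediate
6 | 3-[2-hydroxy-4-(methoxymethoxy)phenyl]-5-methoxy-7-(methoxymethoxy)-2H-chromen-2-one | O=C1Oc2cc(OCOC)cc(OC)c2C=C1c1ccc(OCOC)cc1O | intermediate
7 | 5-methoxy-7-(methoxymethoxy)-3-[4-(methoxymethoxy)-2-(2-methylbut-3-yn-2-yloxy)phenyl]-2H-chromen-2-one | O=C1Oc2cc(OCOC)cc(OC)c2C=C1c1ccc(OCOC)cc1OC(C)(C)C#C | intermediate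
8 | 3-[2-hydroxy-4-(methoxymethoxy)-3-(3-methylbuta-1,2-dien-1-yl)phenyl]-5-methoxy-7-(methoxymethoxy)-2H-chromen-2-one | O=C1Oc2cc(OCOC)cc(OC)c2C=C1c1ccc(OCOC)c(C=C=C(C)C)c1O | intermediate
9 | 5-methoxy-7-(methoxymethoxy)-3-[5-(methoxymethoxy)-2,2-dimethyl-2H-chromen-8-yl]-2H-chromen-2-one | O=C1Oc2cc(OCOC)cc(OC)c2C=C1c1ccc(OCOC)c2c1OC(C)(C)C=C2 | intermediate
10 | rac-5-methoxy-7-(methoxymethoxy)-3-[5-(methoxymethoxy)-2,2-dimethyl-2H-chromen-8-yl]-3,4-dihydro-2H-chromen-2-one | O=C1Oc2cc(OCOC)cc(OC)c2CC1c1ccc(OCOC)c2c1OC(C)(C)C=C2 | intermediate
11 | rac-3-[2-hydroxy-6-methoxy-4-(methoxymethoxy)phenyl]-2-[5-(methoxymethoxy)-2,2-dimethyl-2H-chromen-8-yl]propanal | O=CC(Cc1c(O)cc(OCOC)cc1OC)c1ccc(OCOC)c2c1OC(C)(C)C=C2 | intermediate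
12 | (2R)-3-[2-hydroxy-6-methoxy-4-(methoxymethoxy)phenyl]-2-[5-(methoxymethoxy)-2,2-dimethyl-2H-chromen-8-yl]propan-1-ol | COCOc1cc(O)c(C[C@H](c2ccc(OCOC)c3c2OC(C)(C)C=C3)CO)c(OC)c1 | intermediate
13 | (3R)-5-methoxy-7-(methoxymethoxy)-3-[5-(methoxymethoxy)-2,2-dimethyl-2H-chromen-8-yl]-3,4-dihydro-2H-chromene | COc1cc(OCOC)cc2c1C[C@H](c1ccc(OCOC)c3c1OC(C)(C)C=C3)CO2 | intermediate
14 | (3R)-3-(5-hydroxy-2,2-dimethyl-2H-chromen-8-yl)-5-methoxy-3,4-dihydro-2H-chromen-7-ol | COc1cc(O)cc2c1C[C@H](c1ccc(O)c3c1OC(C)(C)C=C3)CO2 | target

## Step count and risks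

Total steps: 9. Longest linear sequence: 8 (steps 2 to 9 from 3, or steps 1 and 3 to 9 from 1).

**Step 7 (key step).**
- What may go wrong: the aryl ester may be solvolysed by the alkoxide medium before it is hydrogenated. The reduction would then run on a less electrophilic, more slowly racemising species and could stall or become a plain kinetic resolution. The catalyst may also discriminate poorly, because the doubly ortho-substituted ring B is bulkier than the aryl groups of the precedent.
- Fallback: the dynamic step is moved to the aldehyde oxidation level and to another catalyst class. Starting from 10, DIBAL-H (CH2Cl2, −78 °C) gives the lactol 5-methoxy-7-(methoxymethoxy)-3-[5-(methoxymethoxy)-2,2-dimethyl-2H-chromen-8-yl]chroman-2-ol F1, the ring-closed form of 11. F1 is hydrogenated with a ruthenium diphosphine/diamine catalyst of the type used for racemic α-aryl aldehydes (RuCl2[DMM-SDP][trans-DACH] as the matched diastereomer, KOtBu, i-PrOH, H2), with the enantiomer of the catalyst chosen for the R product. The route is rejoined at 12.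

**Step 3.**
- What may go wrong: the doubly ortho-oxygenated, chelated aldehyde is a poor electrophile, and the condensation may stop at the benzylidene stage if the E isomer does not equilibrate, so acyl transfer to O1 stays incomplete.
- Fallback: a Perkin–Oglialoro condensation. Starting from 4, saponification (LiOH, THF/H2O) gives [2-hydroxy-4-(methoxymethoxy)phenyl]acetic acid F2. Heating F2 with 2 in Ac2O/Et3N at 110 °C gives the O2'-acetylated coumarin 2-[5-methoxy-7-(methoxymethoxy)-2-oxo-2H-chromen-3-yl]-5-(methoxymethoxy)phenyl acetate F3. Methanolysis (K2CO3, MeOH) returns to the route at 6.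

**Step 2.**
- What may go wrong: the methoxymethyl cation may attack carbon (the enolisable C3 methylene or the activated ring) instead of oxygen, or the released methanol may open the lactone under acid.
- Fallback: protect after the union. Starting from 3, condensation with 2 under the conditions of step 3 gives 3-(2,4-dihydroxyphenyl)-5-methoxy-7-(methoxymethoxy)-2H-chromen-2-one F4. The coumarin no longer has an acidic methylene, so base can be used: MOMCl/i-Pr2NEt at −20 °C should alkylate the unhindered 4'-OH in preference to the 2'-OH, which is hindered by the coumarin and hydrogen-bonded to its carbonyl. The route is rejoined at 6.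

**Step 6.**
- What may go wrong: hydride delivery to C4 may be slow because of the peri 5-methoxy group and the 3-aryl substituent, and the reactive aryl lactone may be over-reduced by excess silane.
- Fallback: electron-transfer reduction. Starting from 9, Mg in MeOH reduces the conjugated C3=C4 bond and methanolyses the lactone, giving methyl 3-[2-hydroxy-6-methoxy-4-(methoxymethoxy)phenyl]-2-[5-(methoxymethoxy)-2,2-dimethyl-2H-chromen-8-yl]propanoate F5; the unactivated styrene of ring D should not react. F5 is taken into the conditions of step 7 as it is (the first hydride transfer leads to the same aldehyde 11), and the route is rejoined at 12.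

**Step 9.**
- What may go wrong: the acid may add solvent across C3''=C4'' or open ring D, and formaldehyde equivalents released from the acetals may alkylate ring A.
- Fallback: an acid-free cleavage that sequesters the electrophile. Starting from 13, TMSOTf and 2,2'-bipyridyl (MeCN, 0 °C to rt) transfer the methoxymethyl groups to the pyridine nitrogen and give the bis(trimethylsilyl) ether (3R)-5-methoxy-7-(trimethylsilyloxy)-3-[2,2-dimethyl-5-(trimethylsilyloxy)-2H-chromen-8-yl]-3,4-dihydro-2H-chromene F6. Aqueous work-up hydrolyses F6 and returns to the route at 14.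

## Further compounds

F1 | step 7 | 5-methoxy-7-(methoxymethoxy)-3-[5-(methoxymethoxy)-2,2-dimethyl-2H-chromen-8-yl]chroman-2-ol (racemic, anomeric mixture) | OC1Oc2cc(OCOC)cc(OC)c2CC1c1ccc(OCOC)c2c1OC(C)(C)C=C2
F2 | step 3 | [2-hydroxy-4-(methoxymethoxy)phenyl]acetic acid | OC(=O)Cc1ccc(OCOC)cc1O
F3 | step 3 | 2-[5-methoxy-7-(methoxymethoxy)-2-oxo-2H-chromen-3-yl]-5-(methoxymethoxy)phenyl acetate | CC(=O)Oc1cc(OCOC)ccc1C1=Cc2c(OC)cc(OCOC)cc2OC1=O
F4 | step 2 | 3-(2,4-dihydroxyphenyl)-5-methoxy-7-(methoxymethoxy)-2H-chromen-2-one | O=C1Oc2cc(OCOC)cc(OC)c2C=C1c1ccc(O)cc1O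
F5 | step 6 | methyl 3-[2-hydroxy-6-methoxy-4-(methoxymethoxy)phenyl]-2-[5-(methoxymethoxy)-2,2-dimethyl-2H-chromen-8-yl]propanoate (racemic) | COC(=O)C(Cc1c(O)cc(OCOC)cc1OC)c1ccc(OCOC)c2c1OC(C)(C)C=C2
F6 | step 9 | (3R)-5-methoxy-7-(trimethylsilyloxy)-3-[2,2-dimethyl-5-(trimethylsilyloxy)-2H-chromen-8-yl]-3,4-dihydro-2H-chromene | COc1cc(O[Si](C)(C)C)cc2c1C[C@H](c1ccc(O[Si](C)(C)C)c3c1OC(C)(C)C=C3)CO2
A1 | alternative 1 | rac-5-methoxy-7-(methoxymethoxy)-3-[5-(methoxymethoxy)-2,2-dimethyl-2H-chromen-8-yl]-2,3-dihydro-4H-chromen-4-one | COc1cc(OCOC)cc2c1C(=O)C(c1ccc(OCOC)c3c1OC(C)(C)C=C3)CO2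
A2 | alternative 1 | (3R,4R)-5-methoxy-7-(methoxymethoxy)-3-[5-(methoxymethoxy)-2,2-dimethyl-2H-chromen-8-yl]-3,4-dihydro-2H-chromen-4-ol | COc1cc(OCOC)cc2c1[C@H](O)[C@H](c1ccc(OCOC)c3c1OC(C)(C)C=C3)CO2
A3 | alternative 2 | [5-(methoxymethoxy)-2,2-dimethyl-2H-chromen-8-yl]acetic acid | OC(=O)Cc1ccc(OCOC)c2c1OC(C)(C)C=C2
A4 | alternative 2 | (4R)-4-benzyl-3-{[5-(methoxymethoxy)-2,2-dimethyl-2H-chromen-8-yl]acetyl}-1,3-oxazolidin-2-one | O=C(Cc1ccc(OCOC)c2c1OC(C)(C)C=C2)N1[C@H](Cc2ccccc2)COC1=O
A5 | alternative 2 | 2-(bromomethyl)-1-methoxy-3,5-bis(methoxymethoxy)benzene | COCOc1cc(OC)c(CBr)c(OCOC)c1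
A6 | alternative 3 | 5-methoxy-3-(methoxymethoxy)-6-methylidenecyclohexa-2,4-dien-1-one | C=C1C(=O)C=C(OCOC)C=C1OC
A7 | alternative 3 | (3R)-5-methoxy-7-(methoxymethoxy)-3-[5-(methoxymethoxy)-2,2-dimethyl-2H-chromen-8-yl]-3,4-dihydro-2H-chromen-2-one | COc1cc(OCOC)cc2c1C[C@H](c1ccc(OCOC)c3c1OC(C)(C)C=C3)C(=O)O2
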